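**Retrosynthetic overview**

1. The strategy rests on the ester between the tertiary oxygen on C7 of the 7,8-dihydro-6H-isochromen-6-one and the carbonyl of the 2,4-dihydroxy-6-methylbenzoyl ring. This carbonyl is flanked by C2'–OH and C6'–CH3, and the arene is a folded tetraketide. The C7–O–acyl bond and the aryl C1'–C6' bond are therefore cut together, giving the core tertiary alcohol and a triketo acylketene stored as a diketo-dioxinone.
2. Core alcohol: the pyran ring is opened at O2–C3 (6-endo-dig addition of a C1 hydroxymethylene oxygen to the alkyne on C4a). C1 is removed as a γ-formyl group introduced on a silyl dienol ether.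
3. The C7 carbinol comes from reagent-controlled hydroxylation of the α'-methyl enolate of a 3-enynylcyclohexenone, which comes from 3-ethoxycyclohex-2-enone and (E)-pent-2-en-4-yn-1-ol (Stork–Danheiser).
4. The diketo-dioxinone comes from 2,2,6-trimethyl-4H-1,3-dioxin-4-one by two Claisen-type C-acylations.
5. Ring order: carbocycle (purchased), then the pyran ring (step 6), then the benzene ring last (step 11).

Key step: step 11

Remark on numbering: the bicycle is numbered as an isochromene (C1, O2, C3, C4, C4a, C5–C8, C8a); the monocyclic precursors keep cyclohexenone numbers; the polyketide chain is numbered C1' (ester carbonyl) to C8' (terminal methyl).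

Assumption (chemistry): the dichloro camphor oxaziridine is taken to oxidise the sodium enolate of 6 selectively on one face, by analogy with 2-alkyl-1-tetralone enolates. Both enantiomers of the reagent are available from the 10-camphorsulfonic acids, and the route is written for the one that gives the (S) ketol.

**Route**

Step 1
Reactants: 1 (E)-pent-2-en-4-yn-1-ol
Product: 2 tert-butyldimethyl[(E)-pent-2-en-4-ynyloxy]silane
Conditions: TBSCl, imidazole, CH2Cl2, 0 °C to rt
Reagents that add atoms: tert-butyldimethylsilyl chloride, CC(C)(C)[Si](C)(C)Cl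
Why: Imidazole-promoted silylation of a primary allylic alcohol is routine and leaves the acetylenic C–H free for metalation.

Step 2
Reactants: 2 tert-butyldimethyl[(E)-pent-2-en-4-ynyloxy]silane; 3 3-ethoxycyclohex-2-en-1-one
Product: 5 3-[(E)-5-(tert-butyldimethylsilyloxy)pent-3-en-1-ynyl]cyclohex-2-en-1-one, via carbinol adduct 4 (not isolated)
Conditions: 2, n-BuLi, THF, −78 °C; then 3, −78 to 0 °C; then 1 M aq HCl, 0 °C, 20 min
Reagents that add atoms: water, O
Why: Stork–Danheiser sequence, in which the lithium acetylide adds 1,2 to the vinylogous ester carbonyl and cold dilute acid hydrolyses the enol ether with loss of water, transposing the carbonyl to give the 3-alkynyl enone while the primary TBS ether survives the brief acid contact.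

Step 3
Reactants: 5 3-[(E)-5-(tert-butyldimethylsilyloxy)pent-3-en-1-ynyl]cyclohex-2-en-1-one
Product: 6 racemic 3-[(E)-5-(tert-butyldimethylsilyloxy)pent-3-en-1-ynyl]-6-methylcyclohex-2-en-1-one
Conditions: LDA [LiN(iPr)2], THF, −78 °C; MeI, −78 to −30 °C
Reagents that add atoms: iodomethane, CI
Why: Kinetic α'-deprotonation of the enone gives the cross-conjugated lithium enolate, which is C-methylated (enolate alkylation); the new centre is racemic and is flattened again in step 4.

Step 4
Reactants: 6 racemic 3-[(E)-5-(tert-butyldimethylsilyloxy)pent-3-en-1-ynyl]-6-methylcyclohex-2-en-1-one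
Product: 7 (6S)-3-[(E)-5-(tert-butyldimethylsilyloxy)pent-3-en-1-ynyl]-6-hydroxy-6-methylcyclohex-2-en-1-one
Conditions: NaHMDS [NaN(SiMe3)2], THF, −78 °C; [(8,8-dichlorocamphoryl)sulfonyl]oxaziridine (the enantiomer that furnishes the 6S ketol), −78 °C; AcOH quench
Reagents that add atoms: [(8,8-dichlorocamphoryl)sulfonyl]oxaziridine (drawn without its configuration), CC1(C)C2CCC13CS(=O)(=O)N4OC34C2(Cl)Cl
Why: Davis asymmetric enolate hydroxylation, in which kinetic α'-deprotonation gives one ring-fixed tetrasubstituted sodium enolate and oxygen transfer from the camphor-derived N-sulfonyloxaziridine sets the future C7 centre under reagent control, the two chlorine atoms beside the oxaziridine carbon being the element that tells the enolate faces apart.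

Step 5
Reactants: 7 (6S)-3-[(E)-5-(tert-butyldimethylsilyloxy)pent-3-en-1-ynyl]-6-hydroxy-6-methylcyclohex-2-en-1-one
Product: 8 triethyl{[(6S)-3-[(E)-5-(tert-butyldimethylsilyloxy)pent-3-en-1-ynyl]-6-methyl-6-(triethylsilyloxy)cyclohexa-1,3-dien-1-yl]oxy}silane
Conditions: TESOTf (2.5 equiv), Et3N, CH2Cl2, −78 to 0 °C
Reagents that add atoms: triethylsilyl trifluoromethanesulfonate, CC[Si](CC)(CC)OS(=O)(=O)C(F)(F)F
Why: Silyl triflate and amine silylate the tertiary hydroxyl and enolise the ketone (soft enolisation), and because C6 is now quaternary the only enolisable hydrogen is the γ one, so the linear 1-silyloxy-1,3-diene should form.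

Step 6
Reactants: 8 triethyl{[(6S)-3-[(E)-5-(tert-butyldimethylsilyloxy)pent-3-en-1-ynyl]-6-methyl-6-(triethylsilyloxy)cyclohexa-1,3-dien-1-yl]oxy}silane
Product: 11 (7S)-3-[(E)-3-(tert-butyldimethylsilyloxy)prop-1-enyl]-7-methyl-7-(triethylsilyloxy)-7,8-dihydro-6H-isochromen-6-one, via iminium chloride 9 (not isolated), via hydroxymethylene enone 10 (not isolated)
Conditions: (chloromethylene)dimethyliminium chloride (1.1 equiv), CH2Cl2, 0 °C; aq NaOAc, THF, rt; then AgO3SCF3 (silver trifluoromethanesulfonate, 5 mol %), CH2Cl2, rt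
Reagents that add atoms: (chloromethylene)dimethyliminium chloride, C[N+](C)=CCl.[Cl-]; water, O
Why: Vilsmeier–Haack formylation of a dienol ether takes place at the terminal γ-carbon (as in steroidal 3,5-dienol ethers, formylated at C6), buffered hydrolysis releases the formyl group as its hydroxymethylene tautomer, and silver-catalysed 6-endo-dig addition of that enol oxygen to the alkyne (the cycloisomerisation known for alkynyl benzaldehydes, here also a 1,6-oxa-Michael addition to the ynenone) closes the pyran ring without touching the C7 centre.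

Step 7
Reactants: 11 (7S)-3-[(E)-3-(tert-butyldimethylsilyloxy)prop-1-enyl]-7-methyl-7-(triethylsilyloxy)-7,8-dihydro-6H-isochromen-6-one
Product: 12 (7S)-7-hydroxy-3-[(E)-3-hydroxyprop-1-enyl]-7-methyl-7,8-dihydro-6H-isochromen-6-one
Conditions: HF·pyridine, pyridine, THF, 0 °C to rt
Reagents that add atoms: none
Why: Buffered fluoride desilylation should cleave the primary TBS and the tertiary TES ether, while the vinylogous ester core, which is sensitive to amine nucleophiles and strong base, tolerates this weakly acidic medium.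

Step 8
Reactants: 12 (7S)-7-hydroxy-3-[(E)-3-hydroxyprop-1-enyl]-7-methyl-7,8-dihydro-6H-isochromen-6-one
Product: 13 (E)-3-[(7S)-7-hydroxy-7-methyl-6-oxo-7,8-dihydro-6H-isochromen-3-yl]prop-2-enyl acetate (core C7 tertiary alcohol)
Conditions: Ac2O (1.1 equiv), pyridine, CH2Cl2, 0 °C
Reagents that add atoms: acetic anhydride, CC(=O)OC(C)=O
Why: Without an acyl-transfer catalyst the primary allylic alcohol is acetylated far faster than the tertiary α-ketol hydroxyl (chemoselective acylation).

Step 9
Reactants: 14 2,2,6-trimethyl-4H-1,3-dioxin-4-one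
Product: 15 2,2-dimethyl-6-(2-oxopropyl)-4H-1,3-dioxin-4-one
Conditions: LiHMDS [LiN(SiMe3)2] (2 equiv), THF, −78 °C; AcCl (1 equiv); aq HCl work-up
Reagents that add atoms: acetyl chloride, CC(=O)Cl
Why: γ-Deprotonation gives the lithium dienolate of the dioxinone, which is C-acylated at the exocyclic carbon (vinylogous Claisen condensation), the second equivalent of base taking up the more acidic product.

Step 10
Reactants: 15 2,2-dimethyl-6-(2-oxopropyl)-4H-1,3-dioxin-4-one
Product: 16 2,2-dimethyl-6-(2,4-dioxopentyl)-4H-1,3-dioxin-4-one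
Conditions: LDA [LiN(iPr)2] (2.2 equiv), THF, −78 °C; N-methoxy-N-methylacetamide, −78 to −40 °C; aq HCl work-up
Reagents that add atoms: N-methoxy-N-methylacetamide, CC(=O)N(C)OC
Why: Claisen acylation of a dianion, in which the second deprotonation occurs at the terminal methyl group, this more reactive carbanion attacks the Weinreb amide, and the stable N-methoxy chelate prevents over-addition.

Step 11
Reactants: 13 (E)-3-[(7S)-7-hydroxy-7-methyl-6-oxo-7,8-dihydro-6H-isochromen-3-yl]prop-2-enyl acetate; 16 2,2-dimethyl-6-(2,4-dioxopentyl)-4H-1,3-dioxin-4-one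
Product: 20 (7S)-3-[(E)-3-acetoxyprop-1-enyl]-7-methyl-6-oxo-7,8-dihydro-6H-isochromen-7-yl 2,4-dihydroxy-6-methylbenzoate (target), via acylketene 17 (not isolated), via triketo ester 18 (not isolated), via aldol adduct 19 (not isolated)
Conditions: 13, 16 (1.5 equiv, slow addition), PhMe, 110 °C, N2 sweep; then Et3N (cat.), CH2Cl2, rt; then CF3CO2H (cat.), 0 °C to rt
Reagents that add atoms: none
Why: At 110 °C dioxinone 16 loses acetone by retro-[4+2] fragmentation to acylketene 17, a linear and unhindered electrophile that adds the tertiary C7 hydroxyl of 13 through a six-centre transition state in which the acyl oxygen accepts the proton, so triketo ester 18 should form without any activation of the hindered alcohol. The closest known reaction type is thermal dioxinone-to-acylketene trapping by alcohols followed by biomimetic aldol aromatisation of 3,5,7-triketo esters to resorcylates. The benzene ring is closed by attack of the C2' methylene on the C7' methyl ketone, a 6-(enolendo)-exo-trig aldol through the C3' enol (equally allowed as 6-(enolexo) through the ester enol), and loss of water from 19 with enolisation of the two remaining ketones gives the 2,4-dihydroxy-6-methylbenzoate. No stereocentre is created: C7 is quaternary and cannot epimerise, and the transient carbinol centres of 19 vanish on aromatisation. The selectivity needed is acylation at the single free hydroxyl (13 has no other) and aldol closure of C2' on C7' in preference to Claisen closure of C6' on the ester carbonyl or aldol of the terminal methyl on C3'; the tertiary alkyl ester is the poorest and most shielded electrophile of the chain and the methyl group its least acidic carbon, so mild amine catalysis should channel the chain into the orsellinate fold. Catalytic Et3N followed by a trace of acid should leave the allylic acetate and the pyranylidene ketone untouched.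

**Compound list**

1 | (E)-pent-2-en-4-yn-1-ol | C#C/C=C/CO | starting material
2 | tert-butyldimethyl[(E)-pent-2-en-4-ynyloxy]silane | C#C/C=C/CO[Si](C)(C)C(C)(C)C | intermediate
3 | 3-ethoxycyclohex-2-en-1-one | CCOC1=CC(=O)CCC1 | starting material
4 | 3-ethoxy-1-[(E)-5-(tert-butyldimethylsilyloxy)pent-3-en-1-ynyl]cyclohex-2-en-1-ol, racemic, present as its lithium alkoxide (not isolated) | CCOC1=CC(O)(C#C/C=C/CO[Si](C)(C)C(C)(C)C)CCC1 | intermediate
5 | 3-[(E)-5-(tert-butyldimethylsilyloxy)pent-3-en-1-ynyl]cyclohex-2-en-1-one | O=C1C=C(C#C/C=C/CO[Si](C)(C)C(C)(C)C)CCC1 | intermediate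
6 | racemic 3-[(E)-5-(tert-butyldimethylsilyloxy)pent-3-en-1-ynyl]-6-methylcyclohex-2-en-1-one | CC1CCC(C#C/C=C/CO[Si](C)(C)C(C)(C)C)=CC1=O | intermediate
7 | (6S)-3-[(E)-5-(tert-butyldimethylsilyloxy)pent-3-en-1-ynyl]-6-hydroxy-6-methylcyclohex-2-en-1-one | CC(C)(C)[Si](C)(C)OC/C=C/C#CC1=CC(=O)[C@@](C)(O)CC1 | intermediate
8 | triethyl{[(6S)-3-[(E)-5-(tert-butyldimethylsilyloxy)pent-3-en-1-ynyl]-6-methyl-6-(triethylsilyloxy)cyclohexa-1,3-dien-1-yl]oxy}silane | CC(C)(C)[Si](C)(C)OC/C=C/C#CC1=CC[C@](C)(O[Si](CC)(CC)CC)C(O[Si](CC)(CC)CC)=C1 | intermediate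
9 | N-{[(5S)-2-[(E)-5-(tert-butyldimethylsilyloxy)pent-3-en-1-ynyl]-5-methyl-4,5-bis(triethylsilyloxy)cyclohexa-1,3-dien-1-yl]methylidene}-N-methylmethanaminium chloride (not isolated) | C[N+](C)=CC1=C(C#C/C=C/CO[Si](C)(C)C(C)(C)C)C=C(O[Si](CC)(CC)CC)[C@@](C)(O[Si](CC)(CC)CC)C1.[Cl-] | intermediate
10 | (4Z,6S)-4-(hydroxymethylidene)-3-[(E)-5-(tert-butyldimethylsilyloxy)pent-3-en-1-ynyl]-6-methyl-6-(triethylsilyloxy)cyclohex-2-en-1-one, the enol tautomer of the 4-carbaldehyde (not isolated) | O/C=C1/C[C@](C)(O[Si](CC)(CC)CC)C(=O)C=C1C#C/C=C/CO[Si](C)(C)C(C)(C)C | intermediate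
11 | (7S)-3-[(E)-3-(tert-butyldimethylsilyloxy)prop-1-enyl]-7-methyl-7-(triethylsilyloxy)-7,8-dihydro-6H-isochromen-6-one | CC(C)(C)[Si](C)(C)OC/C=C/C1=CC2=CC(=O)[C@@](C)(O[Si](CC)(CC)CC)CC2=CO1 | intermediate
12 | (7S)-7-hydroxy-3-[(E)-3-hydroxyprop-1-enyl]-7-methyl-7,8-dihydro-6H-isochromen-6-one | OC/C=C/C1=CC2=CC(=O)[C@@](C)(O)CC2=CO1 | intermediate
13 | (E)-3-[(7S)-7-hydroxy-7-methyl-6-oxo-7,8-dihydro-6H-isochromen-3-yl]prop-2-enyl acetate | CC(=O)OC/C=C/C1=CC2=CC(=O)[C@@](C)(O)CC2=CO1 | intermediate
14 | 2,2,6-trimethyl-4H-1,3-dioxin-4-one | CC1=CC(=O)OC(C)(C)O1 | starting material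
15 | 2,2-dimethyl-6-(2-oxopropyl)-4H-1,3-dioxin-4-one | CC(=O)CC1=CC(=O)OC(C)(C)O1 | intermediate
16 | 2,2-dimethyl-6-(2,4-dioxopentyl)-4H-1,3-dioxin-4-one | CC(=O)CC(=O)CC1=CC(=O)OC(C)(C)O1 | intermediate
17 | 3,5,7-trioxooct-1-en-1-one, the acylketene (not isolated) | CC(=O)CC(=O)CC(=O)C=C=O | intermediate
18 | (7S)-3-[(E)-3-acetoxyprop-1-enyl]-7-methyl-6-oxo-7,8-dihydro-6H-isochromen-7-yl 3,5,7-trioxooctanoate (not isolated) | CC(=O)OC/C=C/C1=CC2=CC(=O)[C@@](C)(OC(=O)CC(=O)CC(=O)CC(C)=O)CC2=CO1 | intermediate
19 | (7S)-3-[(E)-3-acetoxyprop-1-enyl]-7-methyl-6-oxo-7,8-dihydro-6H-isochromen-7-yl 2-hydroxy-2-methyl-4,6-dioxocyclohexane-1-carboxylate, mixture at the two new ring centres (not isolated) | CC(=O)OC/C=C/C1=CC2=CC(=O)[C@@](C)(OC(=O)C3C(=O)CC(=O)CC3(C)O)CC2=CO1 | intermediate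
20 | (7S)-3-[(E)-3-acetoxyprop-1-enyl]-7-methyl-6-oxo-7,8-dihydro-6H-isochromen-7-yl 2,4-dihydroxy-6-methylbenzoate | CC(=O)OC/C=C/C1=CC2=CC(=O)[C@@](C)(OC(=O)c3c(C)cc(O)cc3O)CC2=CO1 | target

**Step count**

Total step count: 11. Longest linear sequence: 9 steps (steps 1 to 8, then step 11); steps 9 and 10 form the short convergent branch.

**Steps most likely to fail**

Step 11. The acylketene may be consumed by its own enol oxygen (closure to a hydroxypyranone) or by dimerisation faster than the hindered tertiary α-ketol hydroxyl captures it, or the chain may close in the Claisen sense with loss of the alkoxide. The fallback sets out from 13 and uses a pre-formed arene. Commercial 2,4-dihydroxy-6-methylbenzoic acid is persilylated (TBSCl, imidazole, DMF) to tert-butyldimethylsilyl 2,4-bis(tert-butyldimethylsilyloxy)-6-methylbenzoate F1. Mild aqueous acid (AcOH, THF–H2O) cleaves only the silyl ester to give 2,4-bis(tert-butyldimethylsilyloxy)-6-methylbenzoic acid F2. Trifluoroacetic anhydride in CH2Cl2 converts F2 into the mixed trifluoroacetic anhydride F3, which ionises to the aroyl cation and should acylate 13 (the classical esterification of 2,6-disubstituted benzoic acids), giving the bis-silyl ester of the target F4. HF·pyridine frees both phenols, and the route is rejoined at 20.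

Step 6. The Vilsmeier salt may attack the α-carbon of the dienol ether in place of the γ-carbon, or react further with the enone carbonyl of the first-formed product, so that the formyl group is lost or misplaced before ring closure. The fallback sets out from 8 and forms the same C–C bond by a vinylogous Mukaiyama reaction with trimethyl orthoformate and BF3·OEt2 (CH2Cl2, −78 °C), which should give the masked aldehyde, the γ-dimethoxymethyl enone F5. Pyridinium p-toluenesulfonate in wet acetone unmasks it to 10, where the route is rejoined, and 10 is closed to 11 under the silver catalysis of step 6.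

Step 4. Facial discrimination by the reagent may be poor on this cross-conjugated enolate, or γ-deprotonation may compete and divert material to the extended dienolate. The fallback sets out from 6 and replaces induction by resolution. Hydroxylation of the lithium enolate (LDA, THF, −78 °C) with racemic trans-2-(phenylsulfonyl)-3-phenyloxaziridine should give the racemic ketol F6. Its enantiomers are separated by preparative chromatography on a chiral stationary phase (amylose tris(3,5-dimethylphenylcarbamate)), and the (S) enantiomer is 7, where the route is rejoined.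

**Further compounds**

F1 | step 11 | tert-butyldimethylsilyl 2,4-bis(tert-butyldimethylsilyloxy)-6-methylbenzoate | Cc1cc(O[Si](C)(C)C(C)(C)C)cc(O[Si](C)(C)C(C)(C)C)c1C(=O)O[Si](C)(C)C(C)(C)C
F2 | step 11 | 2,4-bis(tert-butyldimethylsilyloxy)-6-methylbenzoic acid | Cc1cc(O[Si](C)(C)C(C)(C)C)cc(O[Si](C)(C)C(C)(C)C)c1C(=O)O
F3 | step 11 | 2,4-bis(tert-butyldimethylsilyloxy)-6-methylbenzoic trifluoroacetic anhydride | Cc1cc(O[Si](C)(C)C(C)(C)C)cc(O[Si](C)(C)C(C)(C)C)c1C(=O)OC(=O)C(F)(F)F
F4 | step 11 | (7S)-3-[(E)-3-acetoxyprop-1-enyl]-7-methyl-6-oxo-7,8-dihydro-6H-isochromen-7-yl 2,4-bis(tert-butyldimethylsilyloxy)-6-methylbenzoate | CC(=O)OC/C=C/C1=CC2=CC(=O)[C@@](C)(OC(=O)c3c(C)cc(O[Si](C)(C)C(C)(C)C)cc3O[Si](C)(C)C(C)(C)C)CC2=CO1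
F5 | step 6 | (6S)-4-(dimethoxymethyl)-3-[(E)-5-(tert-butyldimethylsilyloxy)pent-3-en-1-ynyl]-6-methyl-6-(triethylsilyloxy)cyclohex-2-en-1-one, both C4 epimers | COC(OC)C1C[C@](C)(O[Si](CC)(CC)CC)C(=O)C=C1C#C/C=C/CO[Si](C)(C)C(C)(C)C
F6 | step 4 | racemic 3-[(E)-5-(tert-butyldimethylsilyloxy)pent-3-en-1-ynyl]-6-hydroxy-6-methylcyclohex-2-en-1-one | CC(C)(C)[Si](C)(C)OC/C=C/C#CC1=CC(=O)C(C)(O)CC1
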